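The numbers in the tables were computed on assumed constants.

Split every flask into three fractions of the charge: a of starting material, p of ring, and c in open chains, with dimer and trimer counted by the starting material in them. Asked is y = p/(p + c), the selectivity for ring.

| flask | starting material | temperature | remark | time |
|---|---|---|---|---|
| amber | 0.40 M | 15 °C | run made earlier |  |
| red | 1.6 M | 37 °C | run made earlier |  |
| Sunday's | 0.80 M | 25 °C |  | 40 h |
| Monday's | 0.80 M | 5 °C |  | 40 h |
| Tuesday's | 0.80 M | 45 °C |  | 40 h |

- amber (time / h: ring / %, open dimer / %, open trimer / %): 5.00: 22.7, 19.7, 1.5; 12.0: 22.5, 28.4, 4.8; 25.0: 17.2, 37.4, 12.4; 60.0: 9.4, 44.0, 25.4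
- red (time / h: ring / %, open dimer / %, open trimer / %): 6.00: 0.4, 30.7, 63.7; 12.0: 0.2, 26.5, 72.4; 15.0: 0.5, 25.9, 73.8; 20.0: 0.1, 25.0, 74.9

(readings scatter by 0.5 percentage points)

- the best flask by share of ring in all that became ring or open dimer or open trimer; "all alike" if 1.5 percentage points covers them all (Sunday's / Monday's / Tuesday's / all alike)
- share of ring in all that became ring or open dimer or open trimer, Sunday's
- share of ring in all that became ring or open dimer or open trimer, Monday's
- share of ring in all that became ring or open dimer or open trimer, Tuesday's

**What does amber say of ring against starting material?** At 25.0 h the readings leave a = 33.0%, so p/a reads 0.521.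

**And red?** Its ring reads 0.4% at 6.00 h, with a scatter of 0.5 percentage points. The ratio is smaller there, but its size can't be read.

**Then what do you take for Monday's, the coldest?** I take the symmetric case, p = a, as the zero of the scale; it is a choice, not a measurement. Then y = a/(a + c), and c gives the answer.

**Where does c come from?** I use a clock, z = c/(a + p), and treat the loss to chains as second-order, so z grows with charge times time. Amber at 60.0 h has z = 2.27. Per charge and hour, red at 6.00 h runs 18.6 times faster.

**But Monday's lies below amber, not above.** Its distance from amber is about half the distance from amber to red, so I divide by the square root of that factor. Monday's then has z = 0.702, so c = 41.2%. That gives 41.6%, the balanced share: what ring holds of the converted material when p = a.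

The forecast names Monday's as best, with 1.5% for Sunday's, 50% for Monday's and 0.05% for Tuesday's. For Monday's it says “only about a third has gone to open chains, and the ring holds about half of the product”. My balanced share is lower than its figure.

The flasks give Monday's as best, with 1.22% for Sunday's, 31.8% for Monday's and 0% for Tuesday's.

    starting material ⇌ ring (K = 0.860, k = 0.0260 h⁻¹, Ea = 91.0 kJ mol⁻¹, ΔH = −39.0 kJ mol⁻¹)
    2 starting material → open dimer (k = 0.0310 M⁻¹ h⁻¹, Ea = 70.0 kJ mol⁻¹)
    starting material + open dimer → open trimer (k = 0.0180 M⁻¹ h⁻¹, Ea = 86.0 kJ mol⁻¹)
    (constants at 5 °C)

Monday's has c = 50.8% at 40.0 h, above my 41.2%, with ring 23.7% beside starting material 25.4%, so the balanced share moves from 41.6% to 32.6%. In Monday's p/a stands at 0.582 at 20.0 h and at 0.933 at 40.0 h, and at 40.0 h open dimer is made 2.16 times faster than it is used up. A repeat at −10 °C holds ring 8.78% beside starting material 67.0%, so its balanced share of 61.0% stands against a flask value of 26.6%.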